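**Retrosynthetic overview**

1. The target comes from acidolytic removal of six 4‑methoxybenzyl (PMB) groups from an (E)‑cinnamate, which is made by Wittig union of a C4‑formyl dihydrobenzofuran with the ylide of the (R)‑danshensu bromoacetate.
2. The C4 aldehyde comes from a C4 methyl ester / C3 acid; the carbon on C4 is carried at the carboxyl level from the start.
3. Key disconnection, both bonds in one flask: C2–C3 by chiral‑squaramide aldol–lactonisation of a fluorinated homophthalic anhydride with protected 3,4‑dihydroxybenzaldehyde (sets C2 and C3), and O1–C7a when methoxide opens the lactone and the freed C2 alkoxide displaces fluoride at C7a.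
4. Enabling feature: C3 with its carboxyl carbon and the carbon substituent of C4 sit on the neighbouring benzene carbons C3a and C4, a hidden homophthalic acid. Joining the two carboxyl carbons through one oxygen gives a six‑membered anhydride ring (O, two C=O, C3, C3a, C4) that makes C3–H acidic. Fluorine on C7a, flanked by C7–O and C3a, is the leaving group the C2 alkoxide reaches in a five‑membered closure.
5. Ring order: benzene rings bought; six‑membered anhydride ring (temporary); six‑membered lactone ring (temporary); contraction to the five‑membered dihydrofuran ring.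

Key step: step 6

Remarks: atom names (O1, C2, C3, C3a, C4–C7, C7a) follow benzofuran numbering of the target; PMB = 4‑methoxybenzyl.
Assumption: the quinidine‑derived squaramide is taken to deliver the (3S,4S)‑lactone (enolate attack on the Si face of the aldehyde); should it give the antipode, the quinine‑derived pseudo‑enantiomer is used and nothing else changes.

**Step 1**
Reactants: 1 3‑fluoro‑4‑hydroxybenzoic acid
Product: 3 3‑fluoro‑4‑(PMB‑oxy)benzoic acid, via PMB ester 2 (not isolated)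
Conditions: PMBCl (2.3 equiv), K2CO3, DMF, 60 °C; then NaOH, MeOH–H2O, 60 °C; HCl to pH 3
Reagents that add atoms: 4‑methoxybenzyl chloride, COc1ccc(CCl)cc1; sodium hydroxide, [Na+].[OH-]
Why: Williamson O‑alkylation of phenoxide and carboxylate, followed by saponification of the ester, leaves the aryl PMB ether and the free acid needed for directed metalation.

**Step 2**
Reactants: 3 3‑fluoro‑4‑(PMB‑oxy)benzoic acid
Product: 4 3‑fluoro‑2‑methyl‑4‑(PMB‑oxy)benzoic acid
Conditions: lithium 2,2,6,6‑tetramethylpiperidide (2.2 equiv), THF, −78 °C; MeI, −78 → 0 °C; HCl work‑up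
Reagents that add atoms: iodomethane, CI
Why: Directed ortho‑metalation: the ring hydrogen flanked by the lithium carboxylate and fluorine is the most acidic, so the hindered amide should remove it selectively, and iodomethane traps the aryllithium at −78 °C before lithium fluoride can be lost.

**Step 3**
Reactants: 4 3‑fluoro‑2‑methyl‑4‑(PMB‑oxy)benzoic acid
Product: 5 2‑(carboxymethyl)‑3‑fluoro‑4‑(PMB‑oxy)benzoic acid
Conditions: lithium diisopropylamide (2.5 equiv), THF, −78 → −20 °C; CO2; HCl work‑up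
Reagents that add atoms: carbon dioxide, O=C=O
Why: Carboxylate‑assisted lateral (benzylic) lithiation of the o‑toluic acid and carboxylation of the dianion is the classical homophthalic acid synthesis.

**Step 4**
Reactants: 5 2‑(carboxymethyl)‑3‑fluoro‑4‑(PMB‑oxy)benzoic acid
Product: 6 5‑fluoro‑6‑(PMB‑oxy)isochromane‑1,3‑dione
Conditions: DCC (1.05 equiv), CH2Cl2, 0 °C → rt; filtration
Reagents that add atoms: none
Why: Carbodiimide cyclodehydration of the diacid closes the six‑membered anhydride under neutral conditions that spare the acid‑labile PMB ether.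

**Step 5**
Reactants: 7 3,4‑dihydroxybenzaldehyde
Product: 8 3,4‑bis(PMB‑oxy)benzaldehyde
Conditions: PMBCl (2.3 equiv), K2CO3, DMF, 60 °C
Reagents that add atoms: 4‑methoxybenzyl chloride, COc1ccc(CCl)cc1
Why: Williamson etherification of both phenols; the aldehyde is inert to carbonate.

**Step 6**
Reactants: 6 5‑fluoro‑6‑(PMB‑oxy)isochromane‑1,3‑dione; 8 3,4‑bis(PMB‑oxy)benzaldehyde
Product: 11 (2S,3S)‑2‑[3,4‑bis(PMB‑oxy)phenyl]‑4‑(methoxycarbonyl)‑7‑(PMB‑oxy)‑2,3‑dihydro‑1‑benzofuran‑3‑carboxylic acid, via lactone acid 9 (not isolated), via ring‑opened hydroxy ester 10 (not isolated)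
Conditions: squaramide from 9‑amino‑9‑deoxy‑epi‑quinidine and 3,5‑bis(trifluoromethyl)aniline (5 mol %), MTBE–THF, −15 °C → rt; then NaOMe (5 equiv), DMSO–MeOH (10:1), 85 °C; aq. citric acid
Reagents that add atoms: sodium methoxide, [Na+].[O-]C
Why: The quinuclidine of the squaramide deprotonates the CH2 of anhydride 6 (the future C3, acidified by the anhydride carbonyl and the aryl ring), the hydrogen‑bonded enolate adds to aldehyde 8 to make C2–C3, and the alkoxide closes six‑membered lactone 9 by 6‑exo‑trig acyl transfer onto the aryl‑bound anhydride carbonyl; the closest known reaction type is the cinchona‑squaramide‑catalysed formal cycloaddition of homophthalic anhydride with aromatic aldehydes (Tamura/Perkin‑type aldol–lactonisation). Methoxide then cleaves the lactone at its acyl carbon to alkoxide 10, which forms O1–C7a and the five‑membered ring by 5‑exo‑trig addition–elimination (intramolecular SNAr) on the fluoroarene, the known way from 2‑(2‑fluoroaryl)ethanols to 2,3‑dihydrobenzofurans. C2 (S) is set by the catalyst, which should direct the enolate to the Si face of the aldehyde, and C3 (S) by the trans approach in the same bond‑forming event, trans also being the thermodynamically favoured arrangement. The ring contraction makes or breaks no bond at C2 or C3, and the C3 carboxylate shuts off enolisation, retro‑aldol cleavage and E1cB loss of the aryloxide, so both centres should be carried over unchanged. The step needs enantioface and trans selectivity in the first stage (catalyst control, precedent on the parent anhydride) and chemoselective O‑arylation in the second: fluorine on C7a has no ortho hydrogen, so no aryne can form, the lactone–hydroxy ester equilibrium is drained only through the irreversible five‑membered closure, and the tethered alkoxide outruns external methoxide.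

**Step 7**
Reactants: 11 (2S,3S)‑2‑[3,4‑bis(PMB‑oxy)phenyl]‑4‑(methoxycarbonyl)‑7‑(PMB‑oxy)‑2,3‑dihydro‑1‑benzofuran‑3‑carboxylic acid
Product: 12 (2S,3S)‑2‑[3,4‑bis(PMB‑oxy)phenyl]‑4‑(hydroxymethyl)‑7‑(PMB‑oxy)‑2,3‑dihydro‑1‑benzofuran‑3‑carboxylic acid
Conditions: LiBH4 (6 equiv), THF, 0 → 50 °C; work‑up at pH 5, 0 °C; crude used directly
Reagents that add atoms: none
Why: Chemoselective borohydride reduction of the aryl methyl ester, the C3 acid being held as its lithium carboxylate, which LiBH4 does not reduce and which cannot enolise.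

**Step 8**
Reactants: 12 (2S,3S)‑2‑[3,4‑bis(PMB‑oxy)phenyl]‑4‑(hydroxymethyl)‑7‑(PMB‑oxy)‑2,3‑dihydro‑1‑benzofuran‑3‑carboxylic acid
Product: 13 methyl (2S,3S)‑2‑[3,4‑bis(PMB‑oxy)phenyl]‑4‑(hydroxymethyl)‑7‑(PMB‑oxy)‑2,3‑dihydro‑1‑benzofuran‑3‑carboxylate
Conditions: TMSCHN2, toluene–MeOH (4:1), 0 °C
Reagents that add atoms: (trimethylsilyl)diazomethane, C[Si](C)(C)C=[N+]=[N-]
Why: Diazoalkane O‑methylation esterifies the acid under neutral conditions, leaving the alcohol and the base‑sensitive C3 centre untouched.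

**Step 9**
Reactants: 13 methyl (2S,3S)‑2‑[3,4‑bis(PMB‑oxy)phenyl]‑4‑(hydroxymethyl)‑7‑(PMB‑oxy)‑2,3‑dihydro‑1‑benzofuran‑3‑carboxylate
Product: 14 methyl (2S,3S)‑2‑[3,4‑bis(PMB‑oxy)phenyl]‑4‑formyl‑7‑(PMB‑oxy)‑2,3‑dihydro‑1‑benzofuran‑3‑carboxylate
Conditions: MnO2 (15 equiv), CH2Cl2, rt
Reagents that add atoms: none
Why: MnO2 oxidation is selective for benzylic alcohols and stops at the aldehyde under neutral, heterogeneous conditions.

**Step 10**
Reactants: 15 sodium (2R)‑3‑(3,4‑dihydroxyphenyl)‑2‑hydroxypropanoate (sodium danshensu)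
Product: 16 4‑methoxybenzyl (2R)‑3‑[3,4‑bis(PMB‑oxy)phenyl]‑2‑hydroxypropanoate
Conditions: PMBCl (3.3 equiv), K2CO3, Bu4NI (cat.), DMF, rt
Reagents that add atoms: 4‑methoxybenzyl chloride, COc1ccc(CCl)cc1
Why: Williamson alkylation of carboxylate and phenoxides; carbonate neither deprotonates the secondary alcohol nor enolises the bought (R) centre.

**Step 11**
Reactants: 16 4‑methoxybenzyl (2R)‑3‑[3,4‑bis(PMB‑oxy)phenyl]‑2‑hydroxypropanoate
Product: 17 4‑methoxybenzyl (2R)‑2‑(bromoacetoxy)‑3‑[3,4‑bis(PMB‑oxy)phenyl]propanoate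
Conditions: BrCH2COBr, pyridine, CH2Cl2, −20 → 0 °C
Reagents that add atoms: bromoacetyl bromide, BrCC(Br)=O
Why: O‑acylation of the secondary alcohol by the acid bromide, which reacts far faster than the alkyl bromide end.

**Step 12**
Reactants: 17 4‑methoxybenzyl (2R)‑2‑(bromoacetoxy)‑3‑[3,4‑bis(PMB‑oxy)phenyl]propanoate
Product: 19 4‑methoxybenzyl (2R)‑3‑[3,4‑bis(PMB‑oxy)phenyl]‑2‑[(triphenylphosphoranylidene)acetoxy]propanoate, via phosphonium bromide 18 (not isolated)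
Conditions: PPh3, toluene, rt; then aq. Na2CO3, CH2Cl2, 0 °C
Reagents that add atoms: triphenylphosphine, c1ccc(cc1)P(c1ccccc1)c1ccccc1
Why: SN2 quaternisation of the phosphine by the α‑bromo ester and deprotonation of the acidic phosphonium salt give the ester‑stabilised ylide.

**Step 13**
Reactants: 14 methyl (2S,3S)‑2‑[3,4‑bis(PMB‑oxy)phenyl]‑4‑formyl‑7‑(PMB‑oxy)‑2,3‑dihydro‑1‑benzofuran‑3‑carboxylate; 19 4‑methoxybenzyl (2R)‑3‑[3,4‑bis(PMB‑oxy)phenyl]‑2‑[(triphenylphosphoranylidene)acetoxy]propanoate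
Product: 20 hexa‑PMB‑protected monomethyl lithospermate (five aryl PMB ethers, PMB ester of the lactate carboxyl, methyl ester at C3, (E)‑alkene)
Conditions: toluene, 80 °C
Reagents that add atoms: none
Why: Wittig olefination with a stabilised ylide should give the (E)‑cinnamate, and its neutral conditions avoid E1cB ring opening or epimerisation at the β‑aryloxy ester centre C3.

**Step 14**
Reactants: 20 hexa‑PMB‑protected monomethyl lithospermate
Product: 21 monomethyl lithospermate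
Conditions: TFA–CH2Cl2 (1:5), 1,3‑dimethoxybenzene (40 equiv), 0 °C → rt
Reagents that add atoms: none
Why: Acidolysis (SN1) of the five aryl PMB ethers and the PMB ester, with 1,3‑dimethoxybenzene trapping the benzyl cations by Friedel–Crafts alkylation; methyl ester, cinnamate and the trans ring centres should survive cold trifluoroacetic acid.

**Compound list**

1 | 3‑fluoro‑4‑hydroxybenzoic acid | OC(=O)c1ccc(O)c(F)c1 | starting material
2 | 4‑methoxybenzyl 3‑fluoro‑4‑(PMB‑oxy)benzoate | COc1ccc(COC(=O)c2ccc(OCc3ccc(OC)cc3)c(F)c2)cc1 | intermediate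
3 | 3‑fluoro‑4‑(PMB‑oxy)benzoic acid | COc1ccc(COc2ccc(C(=O)O)cc2F)cc1 | intermediate
4 | 3‑fluoro‑2‑methyl‑4‑(PMB‑oxy)benzoic acid | COc1ccc(COc2ccc(C(=O)O)c(C)c2F)cc1 | intermediate
5 | 2‑(carboxymethyl)‑3‑fluoro‑4‑(PMB‑oxy)benzoic acid | COc1ccc(COc2ccc(C(=O)O)c(CC(=O)O)c2F)cc1 | intermediate
6 | 5‑fluoro‑6‑(PMB‑oxy)isochromane‑1,3‑dione | COc1ccc(COc2ccc3C(=O)OC(=O)Cc3c2F)cc1 | intermediate
7 | 3,4‑dihydroxybenzaldehyde | O=Cc1ccc(O)c(O)c1 | starting material
8 | 3,4‑bis(PMB‑oxy)benzaldehyde | COc1ccc(COc2ccc(C=O)cc2OCc2ccc(OC)cc2)cc1 | intermediate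
9 | (3S,4S)‑3‑[3,4‑bis(PMB‑oxy)phenyl]‑5‑fluoro‑1‑oxo‑6‑(PMB‑oxy)isochromane‑4‑carboxylic acid | OC(=O)[C@H]1c2c(F)c(OCc3ccc(OC)cc3)ccc2C(=O)O[C@@H]1c1ccc(OCc2ccc(OC)cc2)c(OCc2ccc(OC)cc2)c1 | intermediate
10 | (2S,3S)‑2‑[2‑fluoro‑6‑(methoxycarbonyl)‑3‑(PMB‑oxy)phenyl]‑3‑[3,4‑bis(PMB‑oxy)phenyl]‑3‑hydroxypropanoic acid | COC(=O)c1ccc(OCc2ccc(OC)cc2)c(F)c1[C@H](C(=O)O)[C@H](O)c1ccc(OCc2ccc(OC)cc2)c(OCc2ccc(OC)cc2)c1 | intermediate
11 | (2S,3S)‑2‑[3,4‑bis(PMB‑oxy)phenyl]‑4‑(methoxycarbonyl)‑7‑(PMB‑oxy)‑2,3‑dihydro‑1‑benzofuran‑3‑carboxylic acid | OC(=O)[C@H]1c2c(C(=O)OC)ccc(OCc3ccc(OC)cc3)c2O[C@@H]1c1ccc(OCc2ccc(OC)cc2)c(OCc2ccc(OC)cc2)c1 | intermediate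
12 | (2S,3S)‑2‑[3,4‑bis(PMB‑oxy)phenyl]‑4‑(hydroxymethyl)‑7‑(PMB‑oxy)‑2,3‑dihydro‑1‑benzofuran‑3‑carboxylic acid | OC(=O)[C@H]1c2c(CO)ccc(OCc3ccc(OC)cc3)c2O[C@@H]1c1ccc(OCc2ccc(OC)cc2)c(OCc2ccc(OC)cc2)c1 | intermediate
13 | methyl (2S,3S)‑2‑[3,4‑bis(PMB‑oxy)phenyl]‑4‑(hydroxymethyl)‑7‑(PMB‑oxy)‑2,3‑dihydro‑1‑benzofuran‑3‑carboxylate | COC(=O)[C@H]1c2c(CO)ccc(OCc3ccc(OC)cc3)c2O[C@@H]1c1ccc(OCc2ccc(OC)cc2)c(OCc2ccc(OC)cc2)c1 | intermediate
14 | methyl (2S,3S)‑2‑[3,4‑bis(PMB‑oxy)phenyl]‑4‑formyl‑7‑(PMB‑oxy)‑2,3‑dihydro‑1‑benzofuran‑3‑carboxylate | COC(=O)[C@H]1c2c(C=O)ccc(OCc3ccc(OC)cc3)c2O[C@@H]1c1ccc(OCc2ccc(OC)cc2)c(OCc2ccc(OC)cc2)c1 | intermediate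
15 | sodium (2R)‑3‑(3,4‑dihydroxyphenyl)‑2‑hydroxypropanoate | [Na+].[O-]C(=O)[C@H](O)Cc1ccc(O)c(O)c1 | starting material
16 | 4‑methoxybenzyl (2R)‑3‑[3,4‑bis(PMB‑oxy)phenyl]‑2‑hydroxypropanoate | COc1ccc(COC(=O)[C@H](O)Cc2ccc(OCc3ccc(OC)cc3)c(OCc3ccc(OC)cc3)c2)cc1 | intermediate
17 | 4‑methoxybenzyl (2R)‑2‑(bromoacetoxy)‑3‑[3,4‑bis(PMB‑oxy)phenyl]propanoate | COc1ccc(COC(=O)[C@H](OC(=O)CBr)Cc2ccc(OCc3ccc(OC)cc3)c(OCc3ccc(OC)cc3)c2)cc1 | intermediate
18 | phosphonium bromide from 17 and triphenylphosphine | [Br-].COc1ccc(COC(=O)[C@H](OC(=O)C[P+](c2ccccc2)(c2ccccc2)c2ccccc2)Cc2ccc(OCc3ccc(OC)cc3)c(OCc3ccc(OC)cc3)c2)cc1 | intermediate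
19 | 4‑methoxybenzyl (2R)‑3‑[3,4‑bis(PMB‑oxy)phenyl]‑2‑[(triphenylphosphoranylidene)acetoxy]propanoate | COc1ccc(COC(=O)[C@H](OC(=O)C=P(c2ccccc2)(c2ccccc2)c2ccccc2)Cc2ccc(OCc3ccc(OC)cc3)c(OCc3ccc(OC)cc3)c2)cc1 | intermediate
20 | hexa‑PMB‑protected monomethyl lithospermate | COC(=O)[C@H]1c2c(/C=C/C(=O)O[C@H](Cc3ccc(OCc4ccc(OC)cc4)c(OCc4ccc(OC)cc4)c3)C(=O)OCc3ccc(OC)cc3)ccc(OCc3ccc(OC)cc3)c2O[C@@H]1c1ccc(OCc2ccc(OC)cc2)c(OCc2ccc(OC)cc2)c1 | intermediate
21 | monomethyl lithospermate | COC(=O)[C@H]1c2c(/C=C/C(=O)O[C@H](Cc3ccc(O)c(O)c3)C(=O)O)ccc(O)c2O[C@@H]1c1ccc(O)c(O)c1 | target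

**Step count and risks**

Total step count: 14. Longest linear sequence: 10 steps (steps 1–4, 6–9, 13, 14).

Steps most likely to fail:

Step 6. What may go wrong: erosion of enantio‑ and diastereofacial control in the aldol–lactonisation stage, because the fluorinated, alkoxy‑substituted anhydride is more hindered and less acidic than the parent and the aldehyde is electron‑rich. Fallback: auxiliary control by an Evans syn‑aldol, setting out from diacid 5 and coming back at hydroxy ester 10. Double O‑methylation (MeI, K2CO3, DMF) should give methyl 3‑fluoro‑2‑(2‑methoxy‑2‑oxoethyl)‑4‑(PMB‑oxy)benzoate F1. One equivalent of LiOH (THF–H2O, 0 °C) should cleave the unhindered aliphatic ester to the arylacetic acid F2. Activation with pivaloyl chloride and Et3N gives the pivalic mixed anhydride F3, which is not isolated and acylates (S)‑4‑benzyl‑1,3‑oxazolidin‑2‑one (LiCl, Et3N, THF) to the imide F4. Bu2BOTf and i‑Pr2NEt in CH2Cl2 at −78 °C, then aldehyde 8, should give the syn‑aldol adduct F5 with the (S,S) configuration at the two new centres, since the (S)‑auxiliary directs the Z‑boron enolate in the same sense as in its propionate aldols. LiOH/H2O2 (THF–H2O, 0 °C) removes the auxiliary and delivers 10 (or lactone 9 if it closes on acidification), which enters the methoxide stage of step 6 and gives 11.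

Step 14. What may go wrong: capture of 4‑methoxybenzyl cations by the freed catechol rings and acid‑promoted ionisation of the benzylic C2–O1 bond on the fully assembled molecule. Fallback: remove the protecting groups by hydrogenolysis before the alkene exists and join unprotected halves by a Doebner–Knoevenagel condensation, setting out from aldehyde 14 and hydroxy ester 16 and coming back at target 21. Hydrogenolysis of 14 (H2, Pd/C, EtOAc, rt, stopped once the ethers are gone) should give methyl (2S,3S)‑2‑(3,4‑dihydroxyphenyl)‑4‑formyl‑7‑hydroxy‑2,3‑dihydro‑1‑benzofuran‑3‑carboxylate F9. Heating 16 with 2,2‑dimethyl‑1,3‑dioxane‑4,6‑dione (toluene, 100 °C) should give the PMB‑protected malonic half ester F10, and hydrogenolysis (H2, Pd/C) the unprotected (2R)‑2‑[(carboxyacetyl)oxy]‑3‑(3,4‑dihydroxyphenyl)propanoic acid F11. Condensation of F9 with F11 (pyridine, cat. piperidine, 40 °C, under argon) with loss of CO2 should give 21 directly.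

Step 7. What may go wrong: incomplete hydride delivery to the hindered, electron‑rich aryl ester, and lactonisation of the product hydroxy acid onto the C3 carboxyl during acidic work‑up. Fallback: carry the C4 carbon as an amide and reduce it straight to the aldehyde, setting out from lactone acid 9 (isolated after the first stage of step 6) and coming back at aldehyde 14. Aminolysis with morpholine (THF, 60 °C) should give the hydroxy morpholine amide acid F6, not isolated. KOtBu in DMSO at 70 °C should close the dihydrofuran ring by the same intramolecular SNAr to the amide acid F7. TMSCHN2 gives its methyl ester F8, and Cp2Zr(H)Cl (THF, rt) reduces the tertiary amide, but not the methyl ester, to 14.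

**Further compounds**

F1 | step 6 | methyl 3‑fluoro‑2‑(2‑methoxy‑2‑oxoethyl)‑4‑(PMB‑oxy)benzoate | COC(=O)Cc1c(F)c(OCc2ccc(OC)cc2)ccc1C(=O)OC
F2 | step 6 | [2‑fluoro‑6‑(methoxycarbonyl)‑3‑(PMB‑oxy)phenyl]acetic acid | OC(=O)Cc1c(F)c(OCc2ccc(OC)cc2)ccc1C(=O)OC
F3 | step 6 | pivalic mixed anhydride of F2 | CC(C)(C)C(=O)OC(=O)Cc1c(F)c(OCc2ccc(OC)cc2)ccc1C(=O)OC
F4 | step 6 | methyl 2‑{2‑[(4S)‑4‑benzyl‑2‑oxo‑1,3‑oxazolidin‑3‑yl]‑2‑oxoethyl}‑3‑fluoro‑4‑(PMB‑oxy)benzoate | COC(=O)c1ccc(OCc2ccc(OC)cc2)c(F)c1CC(=O)N1[C@@H](Cc2ccccc2)COC1=O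
F5 | step 6 | methyl 2‑{(2S,3S)‑1‑[(4S)‑4‑benzyl‑2‑oxo‑1,3‑oxazolidin‑3‑yl]‑3‑[3,4‑bis(PMB‑oxy)phenyl]‑3‑hydroxy‑1‑oxopropan‑2‑yl}‑3‑fluoro‑4‑(PMB‑oxy)benzoate | COC(=O)c1ccc(OCc2ccc(OC)cc2)c(F)c1[C@H](C(=O)N1[C@@H](Cc2ccccc2)COC1=O)[C@H](O)c1ccc(OCc2ccc(OC)cc2)c(OCc2ccc(OC)cc2)c1
F6 | step 7 | (2S,3S)‑2‑[2‑fluoro‑6‑(morpholine‑4‑carbonyl)‑3‑(PMB‑oxy)phenyl]‑3‑[3,4‑bis(PMB‑oxy)phenyl]‑3‑hydroxypropanoic acid | O=C(N1CCOCC1)c1ccc(OCc2ccc(OC)cc2)c(F)c1[C@H](C(=O)O)[C@H](O)c1ccc(OCc2ccc(OC)cc2)c(OCc2ccc(OC)cc2)c1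
F7 | step 7 | (2S,3S)‑2‑[3,4‑bis(PMB‑oxy)phenyl]‑4‑(morpholine‑4‑carbonyl)‑7‑(PMB‑oxy)‑2,3‑dihydro‑1‑benzofuran‑3‑carboxylic acid | OC(=O)[C@H]1c2c(C(=O)N3CCOCC3)ccc(OCc3ccc(OC)cc3)c2O[C@@H]1c1ccc(OCc2ccc(OC)cc2)c(OCc2ccc(OC)cc2)c1
F8 | step 7 | methyl (2S,3S)‑2‑[3,4‑bis(PMB‑oxy)phenyl]‑4‑(morpholine‑4‑carbonyl)‑7‑(PMB‑oxy)‑2,3‑dihydro‑1‑benzofuran‑3‑carboxylate | COC(=O)[C@H]1c2c(C(=O)N3CCOCC3)ccc(OCc3ccc(OC)cc3)c2O[C@@H]1c1ccc(OCc2ccc(OC)cc2)c(OCc2ccc(OC)cc2)c1
F9 | step 14 | methyl (2S,3S)‑2‑(3,4‑dihydroxyphenyl)‑4‑formyl‑7‑hydroxy‑2,3‑dihydro‑1‑benzofuran‑3‑carboxylate | COC(=O)[C@H]1c2c(C=O)ccc(O)c2O[C@@H]1c1ccc(O)c(O)c1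
F10 | step 14 | 3‑{[(2R)‑3‑[3,4‑bis(PMB‑oxy)phenyl]‑1‑[(4‑methoxybenzyl)oxy]‑1‑oxopropan‑2‑yl]oxy}‑3‑oxopropanoic acid | COc1ccc(COC(=O)[C@H](OC(=O)CC(=O)O)Cc2ccc(OCc3ccc(OC)cc3)c(OCc3ccc(OC)cc3)c2)cc1
F11 | step 14 | (2R)‑2‑[(carboxyacetyl)oxy]‑3‑(3,4‑dihydroxyphenyl)propanoic acid | OC(=O)CC(=O)O[C@H](Cc1ccc(O)c(O)c1)C(=O)O
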